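**Retrosynthetic overview**

1. The target is one 25-membered lactone ring (C1 carbonyl, C2–C24 methylenes, ring oxygen) with no stereocentre. Its O–C24–C23–C22 corner is the skeleton of pent-3-yn-1-ol, so the ring is opened at C21–C22, next to the alkyl-oxygen end.
2. Target ⇐ full hydrogenation of the C21≡C22 cycloalkyne lactone, tetracos-21-yn-24-olide.
3. Cycloalkyne ⇐ ring-closing alkyne metathesis of pent-3-yn-1-yl tricos-21-ynoate; this is the only ring-forming step.
4. Diyne ester ⇐ tricos-21-ynoic acid + pent-3-yn-1-ol; the acid ⇐ C11–C12 bond by copper-catalysed coupling of a dodec-10-ynyl Grignard reagent with 11-bromoundecanoic acid.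
5. The C12 bromide ⇐ undec-10-yn-1-ol by C-methylation and Appel bromination.

Key step: step 5

Remark: ring positions follow the lactone name, C1 = carbonyl carbon to C24 = OCH2, with the ring oxygen as the 25th ring atom; the three starting materials are taken as commercial.

**Route**

Step 1
Reactants: 1 undec-10-yn-1-ol
Product: 3 dodec-10-yn-1-ol, via dilithiated undec-10-yn-1-ol 2 (not isolated)
Conditions: n-BuLi (2.1 equiv), THF, −78 to 0 °C; MeI (1.05 equiv), −78 °C to rt; then H2O
Reagents that add atoms: iodomethane, CI
Why: Two equivalents of n-BuLi give the alkoxide–acetylide dianion, whose carbon terminus is far more nucleophilic towards MeI than the aggregated lithium alkoxide in THF, so this acetylide alkylation (SN2 C-methylation of a dianion) should install the methyl cap without protecting the alcohol.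

Step 2
Reactants: 3 dodec-10-yn-1-ol
Product: 4 12-bromododec-2-yne
Conditions: CBr4, PPh3, CH2Cl2, 0 °C to rt
Reagents that add atoms: tetrabromomethane, BrC(Br)(Br)Br
Why: In this Appel reaction the primary alcohol is activated as an alkoxyphosphonium ion and displaced by bromide under neutral conditions that leave the internal alkyne untouched.

Step 3
Reactants: 4 12-bromododec-2-yne; 5 11-bromoundecanoic acid
Product: 8 tricos-21-ynoic acid, via dodec-10-yn-1-ylmagnesium bromide 6 (not isolated), via chloromagnesium 11-bromoundecanoate 7 (not isolated)
Conditions: 4, Mg, THF, 40 °C; separately 5, MeMgCl (1.0 equiv), THF, −20 °C; combine, Li2CuCl4 (3 mol %), THF, −20 °C to rt; then 1 M HCl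
Reagents that add atoms: none
Why: In this copper-catalysed Grignard–alkyl bromide cross-coupling (Li2CuCl4), the primary Grignard reagent 6, which carries only an inert internal alkyne, displaces the primary bromide of 7 through an alkylcuprate while the carboxyl group is masked as its magnesium salt, forming the C11–C12 bond of the C23 acid.

Step 4
Reactants: 8 tricos-21-ynoic acid; 9 pent-3-yn-1-ol
Product: 11 pent-3-yn-1-yl tricos-21-ynoate, via tricos-21-ynoyl chloride 10 (not isolated)
Conditions: (COCl)2 (1.2 equiv), DMF (cat.), CH2Cl2, 0 °C to rt, volatiles removed; then 9, pyridine, DMAP (cat.), CH2Cl2, 0 °C to rt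
Reagents that add atoms: none
Why: Acylation of the primary alcohol by the acid chloride (formed with oxalyl chloride under Vilsmeier catalysis) is a dependable esterification that involves neither alkyne, with pyridine taking up the HCl.

Step 5
Reactants: 11 pent-3-yn-1-yl tricos-21-ynoate
Product: 12 tetracos-21-yn-24-olide (1-oxacyclopentacos-22-yn-2-one)
Conditions: Mo(≡CC6H4OMe-4)(OSiPh3)3 (5 mol %), 5 Å molecular sieves, toluene (0.002 M), rt
Reagents that add atoms: none
Why: The molybdenum alkylidyne adds to one CH3C≡C terminus in a [2+2] cycloaddition, the metallacyclobutadiene cycloreverts to a substrate-bound alkylidyne, and a second [2+2]/cycloreversion with the other terminus releases the ring, the two methyl caps leaving together as but-2-yne, which the 5 Å sieves sequester so that the equilibrium is pulled forward. The closest known reaction type is ring-closing alkyne metathesis of methyl-capped diyne esters to macrocyclic cycloalkyne lactones with silanolate-ligated molybdenum alkylidynes. The only ring, the 25-membered lactone, is closed end to end between C21 and C22 with the new triple bond endocyclic, and a ring of this size holds the linear C20–C21≡C22–C23 unit without strain. No stereocentre is formed and, unlike alkene metathesis, no double-bond isomers can arise. The selectivity required is ring closure over intermolecular oligomerisation, which high dilution, removal of but-2-yne and the reversibility of oligomer formation (backbiting to the monomeric ring) should secure. The ester is tolerated by the triphenylsilanolate catalyst, and the methyl caps avoid the catalyst-degrading pathways of terminal alkynes.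

Step 6
Reactants: 12 tetracos-21-yn-24-olide
Product: 13 24-tetracosanolide (1-oxacyclopentacosan-2-one)
Conditions: H2 (1 atm), 10% Pd/C, EtOAc, rt
Reagents that add atoms: none
Why: Heterogeneous catalytic hydrogenation over Pd/C should saturate the unstrained ring alkyne through the cis-alkene to the CH2–CH2 unit while the lactone stays intact and no stereocentre is created.

**Compound list**

1 | undec-10-yn-1-ol | C#CCCCCCCCCCO | starting material
2 | dilithiated undec-10-yn-1-ol (lithium alkoxide, lithium acetylide) | [Li]C#CCCCCCCCCCO[Li] | intermediate
3 | dodec-10-yn-1-ol | CC#CCCCCCCCCCO | intermediate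
4 | 12-bromododec-2-yne | CC#CCCCCCCCCCBr | intermediate
5 | 11-bromoundecanoic acid | OC(=O)CCCCCCCCCCBr | starting material
6 | dodec-10-yn-1-ylmagnesium bromide | CC#CCCCCCCCCC[Mg]Br | intermediate
7 | chloromagnesium 11-bromoundecanoate | BrCCCCCCCCCCC(=O)O[Mg]Cl | intermediate
8 | tricos-21-ynoic acid | CC#CCCCCCCCCCCCCCCCCCCCC(=O)O | intermediate
9 | pent-3-yn-1-ol | CC#CCCO | starting material
10 | tricos-21-ynoyl chloride | CC#CCCCCCCCCCCCCCCCCCCCC(=O)Cl | intermediate
11 | pent-3-yn-1-yl tricos-21-ynoate | CC#CCCCCCCCCCCCCCCCCCCCC(=O)OCCC#CC | intermediate
12 | tetracos-21-yn-24-olide (1-oxacyclopentacos-22-yn-2-one) | O=C1CCCCCCCCCCCCCCCCCCCC#CCCO1 | intermediate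
13 | 24-tetracosanolide (1-oxacyclopentacosan-2-one) | O=C1CCCCCCCCCCCCCCCCCCCCCCCO1 | target

**Step count**

Total step count: 6. Longest linear sequence: 6 steps (1 to 13); compounds 5 and 9 enter as commercial partners in steps 3 and 4.

**Steps most likely to fail**

Step 5 (ring-closing alkyne metathesis). Intermolecular metathesis may outrun ring closure and give acyclic oligomers and the cyclic dimer. The alkylidyne may also be deactivated by traces of protic material (residual acid, alcohol, water) or by terminal-alkyne contaminants carried over from incomplete methylation. The fallback sets out from 11 and comes back at 13. Semihydrogenation of both triple bonds (H2, Pd/CaCO3 poisoned with Pb(OAc)2, quinoline, EtOAc) should give (3Z)-pent-3-en-1-yl (21Z)-tricos-21-enoate F1. Ring-closing alkene metathesis with second-generation Grubbs catalyst RuCl2(=CHPh)(H2IMes)(PCy3) in dilute CH2Cl2 at 40 °C, with loss of but-2-ene, should then give tetracos-21-en-24-olide F2 as an E/Z mixture. Hydrogenation under the conditions of step 6 removes the alkene geometry issue and arrives at 13.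

Step 3 (Grignard formation and copper-catalysed coupling). Wurtz-type homocoupling during Grignard formation and incomplete cross-coupling on the sparingly soluble magnesium carboxylate may leave long-chain by-products that are hard to separate from the waxy acid. The fallback sets out from 4 and comes back at 8. Commercial methyl undec-10-enoate is hydroborated with 9-BBN-H (1.0 equiv, THF) to methyl 11-(9-borabicyclo[3.3.1]nonan-9-yl)undecanoate F3. This is coupled in the same flask with 4 in an alkyl–alkyl Suzuki–Miyaura reaction (Pd(OAc)2, PCy3, K3PO4·H2O, THF, rt) to give methyl tricos-21-ynoate F4. Saponification (LiOH, THF/H2O, then HCl) returns to 8.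

Step 1 (dianion methylation). Competing O-methylation of the lithium alkoxide and incomplete C-methylation of a poorly soluble dianion may give mixtures that are difficult to separate. Residual terminal alkyne would later quench the Grignard reagent and poison the molybdenum catalyst. The fallback sets out from 1 and comes back at 3. Silylation (TBSCl, imidazole, DMF) gives tert-butyldimethyl(undec-10-yn-1-yloxy)silane F5. Deprotonation with n-BuLi (THF, −78 °C) gives the lithium acetylide [11-(tert-butyldimethylsilyloxy)undec-1-yn-1-yl]lithium F6, which is methylated with MeI to tert-butyl(dodec-10-yn-1-yloxy)dimethylsilane F7. Desilylation with TBAF in THF returns to 3.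

**Further compounds**

F1 | step 5 | (3Z)-pent-3-en-1-yl (21Z)-tricos-21-enoate | C/C=C\CCCCCCCCCCCCCCCCCCCC(=O)OCC/C=C\C
F2 | step 5 | tetracos-21-en-24-olide (E/Z mixture) | O=C1CCCCCCCCCCCCCCCCCCCC=CCCO1
F3 | step 3 | methyl 11-(9-borabicyclo[3.3.1]nonan-9-yl)undecanoate | COC(=O)CCCCCCCCCCB1C2CCCC1CCC2
F4 | step 3 | methyl tricos-21-ynoate | CC#CCCCCCCCCCCCCCCCCCCCC(=O)OC
F5 | step 1 | tert-butyldimethyl(undec-10-yn-1-yloxy)silane | C#CCCCCCCCCCO[Si](C)(C)C(C)(C)C
F6 | step 1 | [11-(tert-butyldimethylsilyloxy)undec-1-yn-1-yl]lithium | [Li]C#CCCCCCCCCCO[Si](C)(C)C(C)(C)C
F7 | step 1 | tert-butyl(dodec-10-yn-1-yloxy)dimethylsilane | CC#CCCCCCCCCCO[Si](C)(C)C(C)(C)C
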